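**Assumptions (remarks on the chemistry)**

- The side-chain carbons are called C7 (ArCH(OH)), C8 (CH–OAr) and C9 (CH2OH); the flavanone carries the usual numbers. The SMILES corresponds to (2S,7R,8R): the threo 8‑O‑4′ ether of a (2S)-flavanone.
- Compound 13 is taken as a purchased compound.
- The facial sense of the Pd/t‑BuPyOX catalyst on 14 is taken to follow that on other cyclic enones, which points to the (R)-ligand for (2S). A test run with a simple arylboronic acid would settle this; if it showed the opposite, the (S)-ligand would be used with no other change.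

## Structural features

The target is a flavonolignan: a (2S)-5,7-dihydroxyflavanone (phloroglucinol-type ring A, pyranone ring C with the single stereocentre C2) whose ring B is a 3′,5′-dimethoxy-4′-oxyphenyl ring. The 4′-oxygen of ring B is bound to C8 of a 1-(4-hydroxyphenyl)propane-1,3-diol unit, so an alkyl aryl ether flanked by two methoxy groups joins the two halves. C7 and C8 are adjacent and threo (7R,8R). C2 lies nine bonds away across the flat ring B, so neither half can control the other. The fragile points are these: the flavanone opens to the chalcone by retro-oxa-Michael reaction under base, which destroys C2, fastest once the phenols are free; C7 is a 4-hydroxybenzylic alcohol that ionises towards a quinone methide; the benzylic C7–O and C2–O1 bonds and the C4 ketone are exposed to hydrogenolysis. The real difficulty is the threo C7/C8 pair in absolute form next to the hindered ether oxygen: SN2 construction of C8–O on a stereodefined electrophile is hindered and competes with attack at benzylic C7, and the usual aldol construction gives erythro/threo mixtures. The key step exploits the fact that, with C7 as a ketone and C9 as an ester, the C8–H lies between two carbonyl groups and bears the aryloxy oxygen. C8 is then configurationally labile, so the hindered C8–O bond can be made with no stereocontrol and one catalytic reduction can set C7 and C8 together from the racemate. C2 is then set separately by a catalyst under base-free conditions.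

## Logic of the disconnections

**17 ⇒ 16.** The three phenolic O–CH2Ph bonds are cut. The free phenols are what make C2 and C7 labile, so they are revealed last and under neutral conditions. The gain is that every earlier step handles a non-ionisable molecule. The forward step must stop before the C7–O bond, the C2–O1 bond and the C4 ketone react.

**16 ⇒ 15.** The two acetal C–O bonds at O7 and O9 are cut. The 7,9-diol had to be masked for the organolithium and boron chemistry, and one group covers both hydroxyls. The forward step needs acid mild enough not to ionise the benzylic C7–O bond.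

**15 ⇒ 12 + 14.** The C2–C1′ bond between ring C and ring B is cut. C2 is remote, so it must be set by a catalyst; this cut divides the molecule into two halves of similar size and forms C2 without base. The forward step needs face-selective aryl transfer to C2 of 14 that is indifferent to the distant stereocentres of 12.

**14 ⇒ 13.** The two O–benzyl bonds on ring A are cut, so that the ring-A phenols can neither chelate the palladium catalyst nor ionise. The forward step is a double O-alkylation, including the hydrogen-bonded 5-OH.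

**12 ⇒ 9 (through 10 and 11).** The C–B bond is traced back to the C–Br bond, which is carried inert from 4 through all earlier steps. The forward step needs halogen–lithium exchange faster than any deprotonation.

**9 ⇒ 8 ⇒ 7.** The acetal C–O bonds are cut and C9 is returned to the ester level. This leads back to the product of the key step without touching C7 or C8. The forward reduction must not epimerise C8 or trigger retro-aldol cleavage.

**7 ⇒ 5 (key).** Only the C7–H bond is cut, and the C8–H bond is allowed to exchange; no skeletal bond changes. Both adjacent stereocentres and the absolute configuration are traced to a racemate that needs no control at all. The forward step needs racemisation of 5 through 6 to be faster than reduction, one enantiomer to be reduced much faster than the other, and syn selectivity.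

**5 ⇒ 3 + 4.** The C8–O4′ bond is cut. On a racemic, doubly activated electrophile the hindered phenoxide only has to substitute, not to control configuration. The forward step needs O-alkylation to beat attack at chlorine.

**3 ⇒ 2 ⇒ 1.** The C8–Cl bond and then the C8–C9 bond are cut, which leads to a purchased methyl ketone. The forward steps are an enol chlorination limited to one chlorine and a crossed Claisen condensation with a carbonate ester.

## Other disconnections considered

**Alternative 1:** (the first that comes to mind) Cut O1–C2 and C2–C3 of ring C. The forward key step is the 6-endo oxa-Michael cyclisation of the 2′-hydroxychalcone A1, made by Claisen–Schmidt condensation; the side chain comes from an aryloxyacetate enolate aldol that forms C7–C8. The cyclisation is reversible and under thermodynamic control, and C2 is too far from C7/C8 to be induced, so both C2 epimers should form alike. The aldol should give erythro/threo mixtures of racemates. A1 would therefore lead to a set of stereoisomers that differ only at remote centres and are hard to separate. The chosen plan sets all three centres by catalysts and never exposes the flavanone to base.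

**Alternative 2:** Cut C8–O4′ together with C7–OH in the biomimetic sense. The forward key step is an oxidative radical cross-coupling (Ag2O) of flavanone phenol A2 with p-coumaryl alcohol A3 to give quinone methide A4, followed by addition of water at C7. It is the shortest plan, but radical recombination forms C8 without facial control, and water should add to A4 from both faces (aryl ethers with two ortho methoxy groups tend to favour erythro). A3 also homo-couples, and A2, with a free 4′-OH, is the flavanone most prone to ring opening under the oxidising, basic conditions. The chosen plan gives one isomer where this one would need a separation of four.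

**Alternative 3:** Cut C8–O4′ on a stereodefined electrophile. The forward key step is an asymmetric dihydroxylation of the (E)-cinnamate to diol A5, activation as cyclic sulfate A6, and displacement by the phenoxide of 4. SN2 inverts C8, so A6, which comes from the readily dihydroxylated E-alkene, would lead to the erythro ether. The threo ether would need the Z-alkene (a poor dihydroxylation substrate) or a double inversion. In addition, the 4-alkoxybenzylic C7–O bond of A6 is the more reactive site, which would give the 7‑O‑4′ regioisomer. The chosen plan makes the same bond where configuration does not matter and corrects it afterwards.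

Key step: step 4

## Route

Step 1
Reactants: 1 1-[4-(benzyloxy)phenyl]ethan-1-one
Product: 2 ethyl 3-[4-(benzyloxy)phenyl]-3-oxopropanoate
Conditions: NaH (2.5 equiv), (EtO)2CO (3 equiv), THF, reflux; then 1 M HCl, 0 °C
Reagents that add atoms: diethyl carbonate, CCOC(=O)OCC
Why: Crossed Claisen condensation: the methyl ketone enolate is C-acylated by the carbonate and the equilibrium is pulled by deprotonation of the β-ketoester. No stereocentre is formed.

Step 2
Reactants: 2 ethyl 3-[4-(benzyloxy)phenyl]-3-oxopropanoate
Product: 3 ethyl 3-[4-(benzyloxy)phenyl]-2-chloro-3-oxopropanoate (racemic)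
Conditions: SO2Cl2 (1.0 equiv), CH2Cl2, 0 °C to rt
Reagents that add atoms: sulfuryl chloride, O=S(=O)(Cl)Cl
Why: Electrophilic α-chlorination of a β-ketoester through its enol, which is far more nucleophilic than the acyl-deactivated benzyloxyarene; one equivalent limits dichlorination. The new centre C8 is racemic by design.

Step 3
Reactants: 3 ethyl 3-[4-(benzyloxy)phenyl]-2-chloro-3-oxopropanoate (racemic); 4 4-bromo-2,6-dimethoxyphenol
Product: 5 ethyl 3-[4-(benzyloxy)phenyl]-2-(4-bromo-2,6-dimethoxyphenoxy)-3-oxopropanoate (racemic)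
Conditions: K2CO3 (1.5 equiv), acetone, 50 °C
Reagents that add atoms: none
Why: Williamson-type SN2 displacement of a 2-chloro-1,3-dicarbonyl compound by a phenoxide, the reaction used to make 2-aryloxy-β-ketoesters. The phenoxide of 4 has both ortho positions and the para position blocked, so only O-alkylation is possible, and the configuration at C8 is irrelevant.

Step 4
Reactants: 5 ethyl 3-[4-(benzyloxy)phenyl]-2-(4-bromo-2,6-dimethoxyphenoxy)-3-oxopropanoate (racemic)
Product: 7 ethyl (2S,3R)-3-[4-(benzyloxy)phenyl]-2-(4-bromo-2,6-dimethoxyphenoxy)-3-hydroxypropanoate, via enol tautomer 6 (not isolated)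
Conditions: RuCl[(S,S)-TsDPEN](p-cymene) (2 mol %), HCO2H/Et3N (5:2), CH2Cl2, 30 °C
Reagents that add atoms: none
Why: Noyori-type asymmetric transfer hydrogenation of an α-substituted β-ketoester with dynamic kinetic resolution, a reaction type known for α-alkoxy and α-aryloxy β-ketoesters. The Ru–H/N–H unit delivers hydride and proton to the C7 ketone through the six-membered outer-sphere transition state, and the edge-to-face contact between the η6-cymene and the 4-benzyloxyphenyl ring fixes the carbonyl face, so that the (S,S)-ligand should give (3R), which is 7R. The C8–H of 5 lies between the aroyl and ester carbonyls and bears the aryloxy oxygen, so the two enantiomers of 5 should interconvert through enol 6 in the triethylammonium formate medium faster than either is reduced. Only the (2S)-enantiomer can place its C8–OAr bond antiperiplanar to the incoming hydride (polar Felkin–Anh) with the small C8–H, not the ester, turned towards the catalyst-bound aryl group; the (2R)-enantiomer must put the ester or the 2,6-dimethoxyaryloxy group there and should react much more slowly. The whole racemate is therefore funnelled into the (2S,3R) syn (threo) isomer: C7 is set by the catalyst and C8 by the match of substrate and catalyst. No ring is closed. The step needs chemoselectivity for the ketone over the ester, the aryl bromide and the benzyl ether, all of which are inert to the Ru hydride, and the product should be configurationally stable because its C8–H is no longer doubly activated.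

Step 5
Reactants: 7 ethyl (2S,3R)-3-[4-(benzyloxy)phenyl]-2-(4-bromo-2,6-dimethoxyphenoxy)-3-hydroxypropanoate
Product: 8 (1R,2R)-1-[4-(benzyloxy)phenyl]-2-(4-bromo-2,6-dimethoxyphenoxy)propane-1,3-diol
Conditions: LiBH4 (2.5 equiv), THF, 0 °C to rt; then aq. NH4Cl
Reagents that add atoms: none
Why: Borohydride reduction of an ester activated by the α-aryloxy and β-hydroxy groups. C8 is not deprotonated under these conditions, and the descriptor at C8 changes from S to R only because CH2OH ranks below C7.

Step 6
Reactants: 8 (1R,2R)-1-[4-(benzyloxy)phenyl]-2-(4-bromo-2,6-dimethoxyphenoxy)propane-1,3-diol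
Product: 9 (4R,5R)-4-[4-(benzyloxy)phenyl]-5-(4-bromo-2,6-dimethoxyphenoxy)-2,2-dimethyl-1,3-dioxane
Conditions: Me2C(OMe)2 (5 equiv), PPTS (5 mol %), acetone, rt
Reagents that add atoms: 2,2-dimethoxypropane, COC(C)(C)OC
Why: Acid-catalysed transacetalisation of a 1,3-diol to the six-membered acetonide. The reaction takes place at the acetal carbon only, so C7 and C8 are untouched.

Step 7
Reactants: 9 (4R,5R)-4-[4-(benzyloxy)phenyl]-5-(4-bromo-2,6-dimethoxyphenoxy)-2,2-dimethyl-1,3-dioxane
Product: 12 (4-{[(4R,5R)-4-[4-(benzyloxy)phenyl]-2,2-dimethyl-1,3-dioxan-5-yl]oxy}-3,5-dimethoxyphenyl)boronic acid, via aryllithium 10 (not isolated), via lithium triisopropoxyborate 11 (not isolated)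
Conditions: B(OiPr)3 (1.5 equiv), then n-BuLi (1.2 equiv), THF/toluene, −78 °C (in situ quench); to −20 °C; aq. NH4Cl
Reagents that add atoms: triisopropyl borate, CC(C)OB(OC(C)C)OC(C)C; water, O
Why: Bromine–lithium exchange followed by borylation and hydrolysis. The exchange at −78 °C is faster than deprotonation of the benzyl ether or the ring, and the borate present in the flask traps 10 as it forms. The acetal and the stereocentres are inert to these conditions.

Step 8
Reactants: 13 5,7-dihydroxy-4H-chromen-4-one
Product: 14 5,7-bis(benzyloxy)-4H-chromen-4-one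
Conditions: BnBr (2.5 equiv), K2CO3 (3 equiv), DMF, 70 °C
Reagents that add atoms: benzyl bromide, BrCc1ccccc1
Why: Williamson O-benzylation of both phenols; the hydrogen-bonded 5-OH needs the excess of reagent and the warm dipolar solvent. Masking both phenols prevents chelation of the Pd catalyst in step 9.

Step 9
Reactants: 12 (4-{[(4R,5R)-4-[4-(benzyloxy)phenyl]-2,2-dimethyl-1,3-dioxan-5-yl]oxy}-3,5-dimethoxyphenyl)boronic acid; 14 5,7-bis(benzyloxy)-4H-chromen-4-one
Product: 15 (2S)-5,7-bis(benzyloxy)-2-(4-{[(4R,5R)-4-[4-(benzyloxy)phenyl]-2,2-dimethyl-1,3-dioxan-5-yl]oxy}-3,5-dimethoxyphenyl)-2,3-dihydro-4H-chromen-4-one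
Conditions: Pd(OCOCF3)2 (10 mol %), (R)-t-BuPyOX (12 mol %), NH4PF6 (30 mol %), H2O (5 equiv), 14 (1.5 equiv), ClCH2CH2Cl, 60 °C
Reagents that add atoms: none
Why: Pd(II)-catalysed asymmetric conjugate addition of an arylboronic acid to a chromone (cationic Pd/pyridine-oxazoline): transmetalation, enantio-determining syn-carbopalladation of C2=C3, and protonolysis of the Pd enolate by water. C2 is set by the ligand alone, since the stereocentres of 12 are too remote to interfere, and the base-free medium leaves the new flavanone no retro-oxa-Michael path to epimerise. The arylboronic acid has no ortho substituent and should transmetalate readily; the excess of 14 is meant to outrun protodeboronation.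

Step 10
Reactants: 15 (2S)-5,7-bis(benzyloxy)-2-(4-{[(4R,5R)-4-[4-(benzyloxy)phenyl]-2,2-dimethyl-1,3-dioxan-5-yl]oxy}-3,5-dimethoxyphenyl)-2,3-dihydro-4H-chromen-4-one
Product: 16 (2S)-5,7-bis(benzyloxy)-2-(4-{[(1R,2R)-1-[4-(benzyloxy)phenyl]-1,3-dihydroxypropan-2-yl]oxy}-3,5-dimethoxyphenyl)-2,3-dihydro-4H-chromen-4-one
Conditions: AcOH/H2O/THF (3:1:1), 40 °C
Reagents that add atoms: none
Why: Mild acid hydrolysis of the acetonide, which cleaves at the acetal carbon through the tertiary oxocarbenium ion; this is much easier than ionisation of the benzylic C7–O bond while the phenol is still a benzyl ether. The flavanone is stable to dilute acid.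

Step 11
Reactants: 16 (2S)-5,7-bis(benzyloxy)-2-(4-{[(1R,2R)-1-[4-(benzyloxy)phenyl]-1,3-dihydroxypropan-2-yl]oxy}-3,5-dimethoxyphenyl)-2,3-dihydro-4H-chromen-4-one
Product: 17 (2S)-5,7-dihydroxy-2-(4-{[(1R,2R)-1,3-dihydroxy-1-(4-hydroxyphenyl)propan-2-yl]oxy}-3,5-dimethoxyphenyl)-2,3-dihydro-4H-chromen-4-one
Conditions: H2 (1 atm), 10% Pd/C, EtOAc/EtOH (1:1), rt, stopped at full conversion
Reagents that add atoms: none
Why: Catalytic hydrogenolysis of three aryl benzyl ethers under neutral conditions. Cleavage of O–CH2Ph is much faster than hydrogenolysis of the secondary benzylic C7–OH or the C2–O1 bond, and the C4 ketone is a vinylogous ester hydrogen-bonded to the 5-OH. No stereocentre is touched.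

## Compound list

1 | 1-[4-(benzyloxy)phenyl]ethan-1-one | CC(=O)c1ccc(OCc2ccccc2)cc1 | starting material
2 | ethyl 3-[4-(benzyloxy)phenyl]-3-oxopropanoate | CCOC(=O)CC(=O)c1ccc(OCc2ccccc2)cc1 | intermediate
3 | ethyl 3-[4-(benzyloxy)phenyl]-2-chloro-3-oxopropanoate (racemic) | CCOC(=O)C(Cl)C(=O)c1ccc(OCc2ccccc2)cc1 | intermediate
4 | 4-bromo-2,6-dimethoxyphenol | COc1cc(Br)cc(OC)c1O | starting material
5 | ethyl 3-[4-(benzyloxy)phenyl]-2-(4-bromo-2,6-dimethoxyphenoxy)-3-oxopropanoate (racemic) | CCOC(=O)C(Oc1c(OC)cc(Br)cc1OC)C(=O)c1ccc(OCc2ccccc2)cc1 | intermediate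
6 | ethyl 3-[4-(benzyloxy)phenyl]-2-(4-bromo-2,6-dimethoxyphenoxy)-3-hydroxyprop-2-enoate (enol tautomer of 5) | CCOC(=O)C(Oc1c(OC)cc(Br)cc1OC)=C(O)c1ccc(OCc2ccccc2)cc1 | intermediate (not isolated)
7 | ethyl (2S,3R)-3-[4-(benzyloxy)phenyl]-2-(4-bromo-2,6-dimethoxyphenoxy)-3-hydroxypropanoate | CCOC(=O)[C@@H](Oc1c(OC)cc(Br)cc1OC)[C@H](O)c1ccc(OCc2ccccc2)cc1 | intermediate
8 | (1R,2R)-1-[4-(benzyloxy)phenyl]-2-(4-bromo-2,6-dimethoxyphenoxy)propane-1,3-diol | COc1cc(Br)cc(OC)c1O[C@H](CO)[C@H](O)c1ccc(OCc2ccccc2)cc1 | intermediate
9 | (4R,5R)-4-[4-(benzyloxy)phenyl]-5-(4-bromo-2,6-dimethoxyphenoxy)-2,2-dimethyl-1,3-dioxane | COc1cc(Br)cc(OC)c1O[C@@H]1COC(C)(C)O[C@@H]1c1ccc(OCc2ccccc2)cc1 | intermediate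
10 | (4-{[(4R,5R)-4-[4-(benzyloxy)phenyl]-2,2-dimethyl-1,3-dioxan-5-yl]oxy}-3,5-dimethoxyphenyl)lithium | [Li]c1cc(OC)c(O[C@@H]2COC(C)(C)O[C@@H]2c2ccc(OCc3ccccc3)cc2)c(OC)c1 | intermediate (not isolated)
11 | lithium (4-{[(4R,5R)-4-[4-(benzyloxy)phenyl]-2,2-dimethyl-1,3-dioxan-5-yl]oxy}-3,5-dimethoxyphenyl)tri(propan-2-yloxy)borate | [Li+].CC(C)O[B-](OC(C)C)(OC(C)C)c1cc(OC)c(O[C@@H]2COC(C)(C)O[C@@H]2c2ccc(OCc3ccccc3)cc2)c(OC)c1 | intermediate (not isolated)
12 | (4-{[(4R,5R)-4-[4-(benzyloxy)phenyl]-2,2-dimethyl-1,3-dioxan-5-yl]oxy}-3,5-dimethoxyphenyl)boronic acid | OB(O)c1cc(OC)c(O[C@@H]2COC(C)(C)O[C@@H]2c2ccc(OCc3ccccc3)cc2)c(OC)c1 | intermediate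
13 | 5,7-dihydroxy-4H-chromen-4-one | O=c1ccoc2cc(O)cc(O)c12 | starting material
14 | 5,7-bis(benzyloxy)-4H-chromen-4-one | O=c1ccoc2cc(OCc3ccccc3)cc(OCc3ccccc3)c12 | intermediate
15 | (2S)-5,7-bis(benzyloxy)-2-(4-{[(4R,5R)-4-[4-(benzyloxy)phenyl]-2,2-dimethyl-1,3-dioxan-5-yl]oxy}-3,5-dimethoxyphenyl)-2,3-dihydro-4H-chromen-4-one | COc1cc([C@@H]2CC(=O)c3c(OCc4ccccc4)cc(OCc4ccccc4)cc3O2)cc(OC)c1O[C@@H]1COC(C)(C)O[C@@H]1c1ccc(OCc2ccccc2)cc1 | intermediate
16 | (2S)-5,7-bis(benzyloxy)-2-(4-{[(1R,2R)-1-[4-(benzyloxy)phenyl]-1,3-dihydroxypropan-2-yl]oxy}-3,5-dimethoxyphenyl)-2,3-dihydro-4H-chromen-4-one | COc1cc([C@@H]2CC(=O)c3c(OCc4ccccc4)cc(OCc4ccccc4)cc3O2)cc(OC)c1O[C@H](CO)[C@H](O)c1ccc(OCc2ccccc2)cc1 | intermediate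
17 | (2S)-5,7-dihydroxy-2-(4-{[(1R,2R)-1,3-dihydroxy-1-(4-hydroxyphenyl)propan-2-yl]oxy}-3,5-dimethoxyphenyl)-2,3-dihydro-4H-chromen-4-one | COc1cc([C@@H]2CC(=O)c3c(O)cc(O)cc3O2)cc(OC)c1O[C@H](CO)[C@H](O)c1ccc(O)cc1 | target

## Step count and least certain steps

Total step count: 11. Longest linear sequence: 10 steps (1 to 17 through steps 1–7 and 9–11); step 8 is a one-step side branch.

**Step 4 (key step).** The likely failure is incomplete stereoconvergence. The substrate is strongly enolised and internally hydrogen-bonded, so it may racemise more slowly than the matched enantiomer is reduced. The bulky 2,6-dimethoxyaryloxy group may also be unable to take the antiperiplanar position. Either would erode the syn/anti ratio and the enantiomeric purity.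
Fallback (auxiliary-controlled aldol in place of the reduction; sets out from 4 and comes back at 8): O-alkylation of 4 with chloroacetic acid (NaOH, water, reflux) would give 2-(4-bromo-2,6-dimethoxyphenoxy)acetic acid F1. One-pot mixed-anhydride acylation of (4S)-4-benzyl-1,3-oxazolidin-2-one (PivCl, Et3N, LiCl, THF) would give (4S)-4-benzyl-3-[2-(4-bromo-2,6-dimethoxyphenoxy)acetyl]-1,3-oxazolidin-2-one F2. Its Z-boron enolate (Bu2BOTf, i-Pr2NEt, CH2Cl2, −78 °C) should add to commercial 4-(benzyloxy)benzaldehyde through the Zimmerman–Traxler chair to give the Evans syn adduct (4S)-4-benzyl-3-[(2S,3R)-3-[4-(benzyloxy)phenyl]-2-(4-bromo-2,6-dimethoxyphenoxy)-3-hydroxypropanoyl]-1,3-oxazolidin-2-one F3. Reductive removal of the auxiliary with LiBH4 (THF, a little water, 0 °C) would give 8 directly, and the route continues with step 6.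

**Step 9.** The likely failure is slow carbopalladation of the electron-rich, peri-substituted enone, so that protodeboronation of 12 wins. The other risk is an insufficient or opposite facial preference of the catalyst.
Fallback (chalcone route; sets out from 9 and comes back at 15): bromine–lithium exchange on 9 (n-BuLi, THF, −78 °C) and formylation with DMF would give 4-{[(4R,5R)-4-[4-(benzyloxy)phenyl]-2,2-dimethyl-1,3-dioxan-5-yl]oxy}-3,5-dimethoxybenzaldehyde F4. Claisen–Schmidt condensation with commercial 1-[2,4-bis(benzyloxy)-6-hydroxyphenyl]ethan-1-one (KOH, EtOH, rt) would give (E)-1-[2,4-bis(benzyloxy)-6-hydroxyphenyl]-3-(4-{[(4R,5R)-4-[4-(benzyloxy)phenyl]-2,2-dimethyl-1,3-dioxan-5-yl]oxy}-3,5-dimethoxyphenyl)prop-2-en-1-one F5. Oxa-Michael cyclisation, biased by a bifunctional cinchona-thiourea catalyst or simply run with NaOAc in EtOH, would give 15 together with its C2 epimer (2R)-5,7-bis(benzyloxy)-2-(4-{[(4R,5R)-4-[4-(benzyloxy)phenyl]-2,2-dimethyl-1,3-dioxan-5-yl]oxy}-3,5-dimethoxyphenyl)-2,3-dihydro-4H-chromen-4-one F6. F6 is a diastereomer of 15 and would be removed by preparative HPLC; the route continues with step 10.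

**Step 3.** The likely failure is attack of the hindered phenoxide on the chlorine of 3 (reductive dechlorination back to 2), or slow substitution at the congested secondary carbon.
Fallback (carbenoid O–H insertion in place of SN2; sets out from 2 and comes back at 5): Regitz diazo transfer to 2 (4-acetamidobenzenesulfonyl azide, Et3N, MeCN) would give ethyl 3-[4-(benzyloxy)phenyl]-2-diazo-3-oxopropanoate F7. Rh2(OAc)4-catalysed insertion of its carbenoid into the O–H bond of 4 (CH2Cl2, 40 °C) would give 5, and the route continues with step 4.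

**Step 7.** The likely failure is deprotonation competing with the exchange (benzylic OCH2 or ring positions), or protodeboronation of the electron-rich boronic acid during work-up.
Fallback (Pd-catalysed borylation in place of the organolithium; sets out from 9 and comes back at 12): Miyaura borylation of 9 (B2pin2, KOAc, PdCl2(dppf), dioxane, 80 °C) would give 2-(4-{[(4R,5R)-4-[4-(benzyloxy)phenyl]-2,2-dimethyl-1,3-dioxan-5-yl]oxy}-3,5-dimethoxyphenyl)-4,4,5,5-tetramethyl-1,3,2-dioxaborolane F8. Oxidative cleavage of the pinacol ester (NaIO4, NH4OAc, acetone/water, rt) would give 12, and the route continues with step 9.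

**Step 11.** The likely failure is over-reduction: hydrogenolysis of the benzylic C7–OH or of the C2–O1 bond once the phenols are free.
Fallback (order of the last two steps reversed so that the C7 oxygen stays locked in the dioxane during hydrogenolysis; sets out from 15 and ends at 17): hydrogenolysis of 15 (H2, Pd/C, EtOAc/EtOH) would give (2S)-5,7-dihydroxy-2-(4-{[(4R,5R)-4-(4-hydroxyphenyl)-2,2-dimethyl-1,3-dioxan-5-yl]oxy}-3,5-dimethoxyphenyl)-2,3-dihydro-4H-chromen-4-one F9. Its acetonide would then be removed with AcOH/H2O/THF at rt to give 17.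

## Further compounds

F1 | step 4 | 2-(4-bromo-2,6-dimethoxyphenoxy)acetic acid | COc1cc(Br)cc(OC)c1OCC(=O)O
F2 | step 4 | (4S)-4-benzyl-3-[2-(4-bromo-2,6-dimethoxyphenoxy)acetyl]-1,3-oxazolidin-2-one | COc1cc(Br)cc(OC)c1OCC(=O)N1[C@@H](Cc2ccccc2)COC1=O
F3 | step 4 | (4S)-4-benzyl-3-[(2S,3R)-3-[4-(benzyloxy)phenyl]-2-(4-bromo-2,6-dimethoxyphenoxy)-3-hydroxypropanoyl]-1,3-oxazolidin-2-one | COc1cc(Br)cc(OC)c1O[C@H](C(=O)N1[C@@H](Cc2ccccc2)COC1=O)[C@H](O)c1ccc(OCc2ccccc2)cc1
F4 | step 9 | 4-{[(4R,5R)-4-[4-(benzyloxy)phenyl]-2,2-dimethyl-1,3-dioxan-5-yl]oxy}-3,5-dimethoxybenzaldehyde | O=Cc1cc(OC)c(O[C@@H]2COC(C)(C)O[C@@H]2c2ccc(OCc3ccccc3)cc2)c(OC)c1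
F5 | step 9 | (E)-1-[2,4-bis(benzyloxy)-6-hydroxyphenyl]-3-(4-{[(4R,5R)-4-[4-(benzyloxy)phenyl]-2,2-dimethyl-1,3-dioxan-5-yl]oxy}-3,5-dimethoxyphenyl)prop-2-en-1-one | O=C(/C=C/c1cc(OC)c(O[C@@H]2COC(C)(C)O[C@@H]2c2ccc(OCc3ccccc3)cc2)c(OC)c1)c1c(O)cc(OCc2ccccc2)cc1OCc1ccccc1
F6 | step 9 | (2R)-5,7-bis(benzyloxy)-2-(4-{[(4R,5R)-4-[4-(benzyloxy)phenyl]-2,2-dimethyl-1,3-dioxan-5-yl]oxy}-3,5-dimethoxyphenyl)-2,3-dihydro-4H-chromen-4-one | COc1cc([C@H]2CC(=O)c3c(OCc4ccccc4)cc(OCc4ccccc4)cc3O2)cc(OC)c1O[C@@H]1COC(C)(C)O[C@@H]1c1ccc(OCc2ccccc2)cc1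
F7 | step 3 | ethyl 3-[4-(benzyloxy)phenyl]-2-diazo-3-oxopropanoate | CCOC(=O)C(=[N+]=[N-])C(=O)c1ccc(OCc2ccccc2)cc1
F8 | step 7 | 2-(4-{[(4R,5R)-4-[4-(benzyloxy)phenyl]-2,2-dimethyl-1,3-dioxan-5-yl]oxy}-3,5-dimethoxyphenyl)-4,4,5,5-tetramethyl-1,3,2-dioxaborolane | CC1(C)OB(OC1(C)C)c1cc(OC)c(O[C@@H]2COC(C)(C)O[C@@H]2c2ccc(OCc3ccccc3)cc2)c(OC)c1
F9 | step 11 | (2S)-5,7-dihydroxy-2-(4-{[(4R,5R)-4-(4-hydroxyphenyl)-2,2-dimethyl-1,3-dioxan-5-yl]oxy}-3,5-dimethoxyphenyl)-2,3-dihydro-4H-chromen-4-one | COc1cc([C@@H]2CC(=O)c3c(O)cc(O)cc3O2)cc(OC)c1O[C@@H]1COC(C)(C)O[C@@H]1c1ccc(O)cc1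
A1 | alternative 1 | (E)-1-[2,4-bis(benzyloxy)-6-hydroxyphenyl]-3-[4-({1-[4-(benzyloxy)phenyl]-1,3-dihydroxypropan-2-yl}oxy)-3,5-dimethoxyphenyl]prop-2-en-1-one (mixture of side-chain stereoisomers) | O=C(/C=C/c1cc(OC)c(OC(CO)C(O)c2ccc(OCc3ccccc3)cc2)c(OC)c1)c1c(O)cc(OCc2ccccc2)cc1OCc1ccccc1
A2 | alternative 2 | (2S)-5,7-dihydroxy-2-(4-hydroxy-3,5-dimethoxyphenyl)-2,3-dihydro-4H-chromen-4-one | COc1cc([C@@H]2CC(=O)c3c(O)cc(O)cc3O2)cc(OC)c1O
A3 | alternative 2 | 4-[(E)-3-hydroxyprop-1-en-1-yl]phenol (p-coumaryl alcohol) | OC/C=C/c1ccc(O)cc1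
A4 | alternative 2 | (2S)-5,7-dihydroxy-2-(4-{[1-hydroxy-3-(4-oxocyclohexa-2,5-dien-1-ylidene)propan-2-yl]oxy}-3,5-dimethoxyphenyl)-2,3-dihydro-4H-chromen-4-one (quinone methide, both C8 configurations) | COc1cc([C@@H]2CC(=O)c3c(O)cc(O)cc3O2)cc(OC)c1OC(CO)C=C1C=CC(=O)C=C1
A5 | alternative 3 | ethyl (2S,3R)-3-[4-(benzyloxy)phenyl]-2,3-dihydroxypropanoate | CCOC(=O)[C@@H](O)[C@H](O)c1ccc(OCc2ccccc2)cc1
A6 | alternative 3 | ethyl (4S,5R)-5-[4-(benzyloxy)phenyl]-1,3,2-dioxathiolane-4-carboxylate 2,2-dioxide | CCOC(=O)[C@H]1OS(=O)(=O)O[C@@H]1c1ccc(OCc2ccccc2)cc1
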